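**Retrosynthetic overview**
1. The C3–C1'' bond is cut last, after one fluoride deprotection. A C3-magnesiated ring A adds to the (2E,4E,6E,8R)-trienal and the carbinol is oxidised. C8'' comes from an oxazolidinone-directed hydroxymethylation and the triene from a vinylogous Horner–Wadsworth–Emmons reaction.
2. Ring B (cyclohexane, C1'–C6') is cut at C3'–C4' and C5'–C4'. C4' is taken from carbon monoxide. The arms C2'–C3' and C6'–C5' are the two vinyl groups of a 3-(ring A)-penta-1,4-dien-3-ol, made from the C5 ester of ring A and a vinyl nucleophile.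
3. Enabling feature: ring B has a local mirror plane through C1' and C4', and the carbinol carbon C4' is flanked by two identical CH2CH2 arms that meet at the fully substituted C1'. One boron atom can therefore hold both arm ends (C3', C5') in a temporary borinane and pass them one after the other to CO. The second 1,2-shift closes ring B at C3'–C4'.
4. Order of rings: ring A first (N-alkoxy-4-hydroxy-2-pyridone, by an enaminone cyclocondensation that brings in the N–O bond), then the temporary six- and seven-membered boracycles, then ring B. The cis-1,4-diol follows from axial hydride delivery to the C4' ketone.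

Key step: step 5

Remark: ring A is numbered N1, C2(=O), C3 (acyl), C4 (OH), C5 (ring B), C6 (H); ring B runs from C1' (tertiary carbinol) to C6' with C4' the secondary carbinol; the side chain runs from C1'' (C=O) to C10''; the two ring B descriptors are read as the cis-1,4-diol (both hydroxyl groups on one face, ring A and C4'-OH trans) and the side-chain centre as 8''R.

**Step 1**
Reactants: 1 dimethyl 3-oxopentanedioate; 2 O-[2-(trimethylsilyl)ethyl]hydroxylamine hydrochloride
Product: 5 methyl 4-hydroxy-6-oxo-1-[2-(trimethylsilyl)ethoxy]-1,6-dihydropyridine-3-carboxylate, via dimethylaminomethylidene diester 3 (not isolated), via alkoxyaminomethylidene diester 4 (not isolated)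
Conditions: Me2NCH(OMe)2 (1.0 equiv), THF, 0 °C to rt; 2, MeOH, rt; NaOMe (1.1 equiv), MeOH, 65 °C; aq. HCl work-up
Reagents that add atoms: N,N-dimethylformamide dimethyl acetal, COC(OC)N(C)C
Why: Enaminone cyclocondensation: the amide acetal condenses with one activated CH2, the alkoxyammonium salt exchanges the dimethylamino group, and the deprotonated N–H lactamises onto the distal ester, which should give ring A with the N–O bond, the C6–H carbon and the C5 ester in place.

**Step 2**
Reactants: 5 methyl 4-hydroxy-6-oxo-1-[2-(trimethylsilyl)ethoxy]-1,6-dihydropyridine-3-carboxylate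
Product: 6 methyl 6-oxo-1,4-bis[2-(trimethylsilyl)ethoxy]-1,6-dihydropyridine-3-carboxylate
Conditions: Me3SiCH2CH2OH, PPh3, DIAD, THF, 0 °C to rt
Reagents that add atoms: 2-(trimethylsilyl)ethanol, C[Si](C)(C)CCO
Why: Mitsunobu etherification: the vinylogous acid O4–H is acidic enough to protonate the betaine and, with nitrogen already substituted, alkylation should occur at O4, so that ring A carries two groups that fall to fluoride at the end.

**Step 3**
Reactants: 6 methyl 6-oxo-1,4-bis[2-(trimethylsilyl)ethoxy]-1,6-dihydropyridine-3-carboxylate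
Product: 8 5-(3-hydroxypenta-1,4-dien-3-yl)-1,4-bis[2-(trimethylsilyl)ethoxy]pyridin-2(1H)-one, via vinyl ketone 7 (not isolated)
Conditions: CH2=CHMgBr (4 equiv), CeCl3 (anhydrous, 4 equiv), THF, -78 °C to 0 °C; aq. NH4Cl
Reagents that add atoms: vinylmagnesium bromide, C=C[Mg]Br
Why: Double 1,2-addition of an organocerium reagent to an ester: the oxophilic and weakly basic CH2=CHCeCl2 should add to the ester and then to the carbonyl carbon of the transient vinyl ketone 7 in preference to its terminal carbon or to C6 of ring A, which sets up the fully substituted C1' with two identical arms.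

**Step 4**
Reactants: 8 5-(3-hydroxypenta-1,4-dien-3-yl)-1,4-bis[2-(trimethylsilyl)ethoxy]pyridin-2(1H)-one
Product: 9 5-[3-(triethylsilyloxy)penta-1,4-dien-3-yl]-1,4-bis[2-(trimethylsilyl)ethoxy]pyridin-2(1H)-one
Conditions: Et3SiOTf, 2,6-lutidine, CH2Cl2, -78 °C
Reagents that add atoms: triethylsilyl trifluoromethanesulfonate, CC[Si](CC)(CC)OS(=O)(=O)C(F)(F)F
Why: Silyl triflate silylation of a hindered tertiary alcohol under lutidine buffering at low temperature should avoid ionisation of the doubly allylic carbinol and removes the O–H that would consume B–H in step 5.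

**Step 5**
Reactants: 9 5-[3-(triethylsilyloxy)penta-1,4-dien-3-yl]-1,4-bis[2-(trimethylsilyl)ethoxy]pyridin-2(1H)-one
Product: 13 5-[4-oxo-1-(triethylsilyloxy)cyclohexyl]-1,4-bis[2-(trimethylsilyl)ethoxy]pyridin-2(1H)-one, via B-thexylborinane 10 (not isolated), via acylborepane 11 (not isolated), via hydroxyborinic acid 12 (not isolated)
Conditions: BH3·THF, Me2C=CMe2, THF, 0 °C (gives ThxBH2); 9 added slowly, THF (0.02 M), 0 °C to rt; CO (70 atm), H2O (2 equiv), 50 °C; 30% H2O2, aq. NaOAc, 0 °C to 40 °C
Reagents that add atoms: carbon monoxide, [C-]#[O+]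
Why: Thexylborane should add to both vinyl groups with boron on the terminal carbons C3' and C5', the second addition being intramolecular and endo, so that the six-membered B-thexylborinane 10 is the temporary ring that ties the two arm ends together. CO then binds to boron and a first 1,2-shift carries one arm end from boron to the carbonyl carbon, which widens the ring to the seven-membered acylborane 11; a second 1,2-shift carries the other arm end from boron to the same carbon, forms the C3'–C4' bond and thereby contracts the boracycle to the six-membered carbocycle (ring B), whose boraepoxide is opened by water to 12. Water halts the sequence before a third shift, the tertiary thexyl group is the poorest migrating group, and buffered H2O2 should then cleave both remaining B–C bonds and release ketone 13. The closest known reaction type is the cyclic hydroboration–carbonylation of 1,4- and 1,5-dienes to cyclic ketones (stitching with boron and riveting with CO), in which two carbon termini of like, nucleophilic polarity are joined through one CO carbon. No stereocentre is formed, because 13 keeps the mirror plane through C1' and C4' and the two arms of 9 are enantiotopic, so that either order of migration gives the same product. The step needs terminal regioselectivity, ring formation in preference to chain growth and attack on the vinyl groups only, which are secured by the fully substituted C1' (it shields C2' and C6' and exerts a geminal-substituent effect), by slow addition at high dilution and by the low reactivity of the push–pull ring A and its silyl and silylethyl ethers toward a hindered monoalkylborane.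

**Step 6**
Reactants: 13 5-[4-oxo-1-(triethylsilyloxy)cyclohexyl]-1,4-bis[2-(trimethylsilyl)ethoxy]pyridin-2(1H)-one
Product: 14 5-[cis-4-hydroxy-1-(triethylsilyloxy)cyclohexyl]-1,4-bis[2-(trimethylsilyl)ethoxy]pyridin-2(1H)-one (C1'-O and C4'-O on one face)
Conditions: NaBH4, MeOH/THF, -40 °C
Reagents that add atoms: none
Why: Borohydride reduction of a conformationally biased cyclohexanone: with ring A equatorial and the C1' silyloxy group axial, the small hydride should attack C4' along the axial trajectory and give the equatorial alcohol, so that C4'-OH is trans to ring A and cis to C1'-O (both centres become stereogenic here), the minor epimer being removed by chromatography.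

**Step 7**
Reactants: 14 5-[cis-4-hydroxy-1-(triethylsilyloxy)cyclohexyl]-1,4-bis[2-(trimethylsilyl)ethoxy]pyridin-2(1H)-one
Product: 15 5-[cis-4-(tert-butyldimethylsilyloxy)-1-(triethylsilyloxy)cyclohexyl]-1,4-bis[2-(trimethylsilyl)ethoxy]pyridin-2(1H)-one
Conditions: t-BuMe2SiCl, imidazole, DMF, rt
Reagents that add atoms: tert-butyldimethylsilyl chloride, CC(C)(C)[Si](C)(C)Cl
Why: Imidazole-promoted silylation of the unhindered equatorial alcohol leaves no acidic or oxidisable O–H for steps 19 and 20 and does not touch either ring B centre.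

**Step 8**
Reactants: 15 5-[cis-4-(tert-butyldimethylsilyloxy)-1-(triethylsilyloxy)cyclohexyl]-1,4-bis[2-(trimethylsilyl)ethoxy]pyridin-2(1H)-one
Product: 16 5-[cis-4-(tert-butyldimethylsilyloxy)-1-(triethylsilyloxy)cyclohexyl]-3-iodo-1,4-bis[2-(trimethylsilyl)ethoxy]pyridin-2(1H)-one
Conditions: NIS, MeCN, 0 °C to rt, dark
Reagents that add atoms: N-iodosuccinimide, O=C1CCC(=O)N1I
Why: Electrophilic aromatic iodination: C3 is the only free nucleophilic position of the 4-alkoxy-2-pyridone (ortho to O4 and alpha to C2=O), so iodination there should fix the site of the later metalation.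

**Step 9**
Reactants: 17 (R)-4-benzyloxazolidin-2-one; 18 butanoyl chloride
Product: 19 (R)-4-benzyl-3-butanoyloxazolidin-2-one
Conditions: n-BuLi, THF, -78 °C; 18, -78 °C to 0 °C
Reagents that add atoms: none
Why: N-acylation of the lithiated oxazolidinone with an acid chloride is a standard way to load the auxiliary and leaves its stereocentre untouched.

**Step 10**
Reactants: 19 (R)-4-benzyl-3-butanoyloxazolidin-2-one
Product: 20 (R)-4-benzyl-3-[(2S)-2-(hydroxymethyl)butanoyl]oxazolidin-2-one
Conditions: TiCl4, iPr2NEt, CH2Cl2, 0 °C; 1,3,5-trioxane, TiCl4, 0 °C; aq. NH4Cl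
Reagents that add atoms: 1,3,5-trioxane, C1OCOCO1
Why: Evans-type titanium enolate hydroxymethylation: the chelated Z-enolate should be attacked by TiCl4-activated formaldehyde on the face opposite the benzyl group, which with the (R)-auxiliary gives the (2S)-imide, the arrangement that becomes 8''R.

**Step 11**
Reactants: 20 (R)-4-benzyl-3-[(2S)-2-(hydroxymethyl)butanoyl]oxazolidin-2-one
Product: 21 (R)-4-benzyl-3-[(2S)-2-{[(tert-butyldimethylsilyl)oxy]methyl}butanoyl]oxazolidin-2-one
Conditions: t-BuMe2SiCl, imidazole, CH2Cl2, 0 °C to rt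
Reagents that add atoms: tert-butyldimethylsilyl chloride, CC(C)(C)[Si](C)(C)Cl
Why: Mild imidazole-promoted silylation differentiates the two future CH2O termini before the imide is reduced and should avoid retro-aldol loss of formaldehyde.

**Step 12**
Reactants: 21 (R)-4-benzyl-3-[(2S)-2-{[(tert-butyldimethylsilyl)oxy]methyl}butanoyl]oxazolidin-2-one
Product: 22 (2R)-2-{[(tert-butyldimethylsilyl)oxy]methyl}butan-1-ol
Conditions: LiBH4, MeOH (1 equiv), Et2O, 0 °C
Reagents that add atoms: none
Why: Reductive cleavage of the auxiliary with LiBH4 attacks the exocyclic imide carbonyl, and a cold neutral work-up should prevent the 1,3-silyl migration that would racemise the product.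

**Step 13**
Reactants: 22 (2R)-2-{[(tert-butyldimethylsilyl)oxy]methyl}butan-1-ol
Product: 23 (2S)-2-{[(tert-butyldimethylsilyl)oxy]methyl}butanal
Conditions: TEMPO (cat.), PhI(OAc)2, CH2Cl2, rt
Reagents that add atoms: none
Why: Oxoammonium (TEMPO) oxidation stops at the aldehyde and runs without base, so the alpha stereocentre should be kept and the silyloxy group should not be eliminated.

**Step 14**
Reactants: 24 ethyl (2E,4E)-hexa-2,4-dienoate
Product: 25 ethyl (2E,4E)-6-bromohexa-2,4-dienoate
Conditions: NBS, AIBN (cat.), PhCF3, 85 °C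
Reagents that add atoms: N-bromosuccinimide, O=C1CCC(=O)N1Br
Why: Wohl–Ziegler bromination: hydrogen abstraction from the terminal methyl group gives an ester-conjugated pentadienyl radical that should take up bromine at the terminus and so keep the conjugated (E,E)-dienoate.

**Step 15**
Reactants: 25 ethyl (2E,4E)-6-bromohexa-2,4-dienoate
Product: 26 ethyl (2E,4E)-6-(diethoxyphosphoryl)hexa-2,4-dienoate
Conditions: P(OEt)3, neat, 120 °C
Reagents that add atoms: triethyl phosphite, CCOP(OCC)OCC
Why: Michaelis–Arbuzov reaction of a primary allylic bromide should proceed by direct displacement and dealkylation without change of the diene geometry.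

**Step 16**
Reactants: 23 (2S)-2-{[(tert-butyldimethylsilyl)oxy]methyl}butanal; 26 ethyl (2E,4E)-6-(diethoxyphosphoryl)hexa-2,4-dienoate
Product: 27 ethyl (2E,4E,6E,8R)-8-{[(tert-butyldimethylsilyl)oxy]methyl}deca-2,4,6-trienoate
Conditions: 26, LiN(SiMe3)2, THF, -78 °C; 23, -78 °C to 0 °C
Reagents that add atoms: none
Why: Vinylogous Horner–Wadsworth–Emmons olefination with a stabilised phosphonate anion should form the new C6''=C7'' bond with E geometry, and the low temperature protects the alpha stereocentre of the aldehyde.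

**Step 17**
Reactants: 27 ethyl (2E,4E,6E,8R)-8-{[(tert-butyldimethylsilyl)oxy]methyl}deca-2,4,6-trienoate
Product: 28 (2E,4E,6E,8R)-8-{[(tert-butyldimethylsilyl)oxy]methyl}deca-2,4,6-trien-1-ol
Conditions: iBu2AlH (2.2 equiv), CH2Cl2, -78 °C; aq. potassium sodium tartrate
Reagents that add atoms: none
Why: 1,2-Reduction of the conjugated ester with iBu2AlH should give the trienol without touching the triene or the silyl ether.

**Step 18**
Reactants: 28 (2E,4E,6E,8R)-8-{[(tert-butyldimethylsilyl)oxy]methyl}deca-2,4,6-trien-1-ol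
Product: 29 (2E,4E,6E,8R)-8-{[(tert-butyldimethylsilyl)oxy]methyl}deca-2,4,6-trienal
Conditions: MnO2, CH2Cl2, rt, dark
Reagents that add atoms: none
Why: Allylic oxidation with MnO2 is neutral and selective for the trienylic alcohol, so alkene geometry and C8'' should be kept.

**Step 19**
Reactants: 16 5-[cis-4-(tert-butyldimethylsilyloxy)-1-(triethylsilyloxy)cyclohexyl]-3-iodo-1,4-bis[2-(trimethylsilyl)ethoxy]pyridin-2(1H)-one; 29 (2E,4E,6E,8R)-8-{[(tert-butyldimethylsilyl)oxy]methyl}deca-2,4,6-trienal
Product: 31 3-[(2E,4E,6E,8R)-8-{[(tert-butyldimethylsilyl)oxy]methyl}-1-hydroxydeca-2,4,6-trien-1-yl]-5-[cis-4-(tert-butyldimethylsilyloxy)-1-(triethylsilyloxy)cyclohexyl]-1,4-bis[2-(trimethylsilyl)ethoxy]pyridin-2(1H)-one (both C1'' epimers), via C3 arylmagnesium chloride 30 (not isolated)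
Conditions: iPrMgCl·LiCl, THF, -40 °C; 29, -78 °C to -20 °C; aq. NH4Cl
Reagents that add atoms: none
Why: Iodine–magnesium exchange should give the C3 Grignard reagent 30, stabilised between C2=O and O4, and its 1,2-addition to the aldehyde carbon of 29 (Grignard addition) gives the carbinol as a mixture of C1'' epimers, which is of no consequence because step 20 removes this centre.

**Step 20**
Reactants: 31 protected C1'' carbinol (both epimers)
Product: 32 3-[(2E,4E,6E,8R)-8-{[(tert-butyldimethylsilyl)oxy]methyl}deca-2,4,6-trienoyl]-5-[cis-4-(tert-butyldimethylsilyloxy)-1-(triethylsilyloxy)cyclohexyl]-1,4-bis[2-(trimethylsilyl)ethoxy]pyridin-2(1H)-one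
Conditions: MnO2, CH2Cl2, rt, dark
Reagents that add atoms: none
Why: The carbinol is both trienylic and bound to ring A, so MnO2 oxidation should convert both epimers into the single trienone under neutral conditions that spare the polyene and all protecting groups.

**Step 21**
Reactants: 32 fully protected trienone
Product: 33 1,4-dihydroxy-5-(cis-1,4-dihydroxycyclohexyl)-3-[(2E,4E,6E,8R)-8-(hydroxymethyl)deca-2,4,6-trienoyl]pyridin-2(1H)-one (target)
Conditions: Bu4NF (excess), AcOH, THF, 0 °C to rt, dark; pH 5 buffer work-up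
Reagents that add atoms: none
Why: Fluoride-induced global deprotection: Si–O cleavage of the three silyl ethers and fluoride-triggered fragmentation of the two 2-(trimethylsilyl)ethyl groups (both oxygens are good leaving groups, comparable to carboxylates) should release all five hydroxyl groups, while acetic acid buffering guards C8'', the triene and the tertiary carbinol.

**Compound list**
1 | dimethyl 3-oxopentanedioate | COC(=O)CC(=O)CC(=O)OC | starting material
2 | O-[2-(trimethylsilyl)ethyl]hydroxylamine hydrochloride | C[Si](C)(C)CCON.Cl | starting material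
3 | dimethyl 2-[(dimethylamino)methylidene]-3-oxopentanedioate | COC(=O)CC(=O)C(=CN(C)C)C(=O)OC | intermediate
4 | dimethyl 3-oxo-2-({[2-(trimethylsilyl)ethoxy]amino}methylidene)pentanedioate | COC(=O)CC(=O)C(=CNOCC[Si](C)(C)C)C(=O)OC | intermediate
5 | methyl 4-hydroxy-6-oxo-1-[2-(trimethylsilyl)ethoxy]-1,6-dihydropyridine-3-carboxylate | COC(=O)c1cn(OCC[Si](C)(C)C)c(=O)cc1O | intermediate
6 | methyl 6-oxo-1,4-bis[2-(trimethylsilyl)ethoxy]-1,6-dihydropyridine-3-carboxylate | COC(=O)c1cn(OCC[Si](C)(C)C)c(=O)cc1OCC[Si](C)(C)C | intermediate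
7 | 5-(prop-2-enoyl)-1,4-bis[2-(trimethylsilyl)ethoxy]pyridin-2(1H)-one | C=CC(=O)c1cn(OCC[Si](C)(C)C)c(=O)cc1OCC[Si](C)(C)C | intermediate
8 | 5-(3-hydroxypenta-1,4-dien-3-yl)-1,4-bis[2-(trimethylsilyl)ethoxy]pyridin-2(1H)-one | C=CC(O)(C=C)c1cn(OCC[Si](C)(C)C)c(=O)cc1OCC[Si](C)(C)C | intermediate
9 | 5-[3-(triethylsilyloxy)penta-1,4-dien-3-yl]-1,4-bis[2-(trimethylsilyl)ethoxy]pyridin-2(1H)-one | C=CC(O[Si](CC)(CC)CC)(C=C)c1cn(OCC[Si](C)(C)C)c(=O)cc1OCC[Si](C)(C)C | intermediate
10 | 5-[1-(2,3-dimethylbutan-2-yl)-4-(triethylsilyloxy)borinan-4-yl]-1,4-bis[2-(trimethylsilyl)ethoxy]pyridin-2(1H)-one | CC(C)C(C)(C)B1CCC(O[Si](CC)(CC)CC)(CC1)c1cn(OCC[Si](C)(C)C)c(=O)cc1OCC[Si](C)(C)C | intermediate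
11 | 5-[1-(2,3-dimethylbutan-2-yl)-2-oxo-5-(triethylsilyloxy)borepan-5-yl]-1,4-bis[2-(trimethylsilyl)ethoxy]pyridin-2(1H)-one (racemic) | CC(C)C(C)(C)B1CCC(O[Si](CC)(CC)CC)(CCC1=O)c1cn(OCC[Si](C)(C)C)c(=O)cc1OCC[Si](C)(C)C | intermediate
12 | (2,3-dimethylbutan-2-yl){1-hydroxy-4-(triethylsilyloxy)-4-[6-oxo-1,4-bis(2-trimethylsilylethoxy)-1,6-dihydropyridin-3-yl]cyclohexyl}borinic acid | CC(C)C(C)(C)B(O)C1(O)CCC(O[Si](CC)(CC)CC)(CC1)c1cn(OCC[Si](C)(C)C)c(=O)cc1OCC[Si](C)(C)C | intermediate
13 | 5-[4-oxo-1-(triethylsilyloxy)cyclohexyl]-1,4-bis[2-(trimethylsilyl)ethoxy]pyridin-2(1H)-one | O=C1CCC(O[Si](CC)(CC)CC)(CC1)c1cn(OCC[Si](C)(C)C)c(=O)cc1OCC[Si](C)(C)C | intermediate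
14 | 5-[cis-4-hydroxy-1-(triethylsilyloxy)cyclohexyl]-1,4-bis[2-(trimethylsilyl)ethoxy]pyridin-2(1H)-one | c1c(OCC[Si](C)(C)C)c([C@]2(O[Si](CC)(CC)CC)CC[C@@H](O)CC2)cn(OCC[Si](C)(C)C)c1=O | intermediate
15 | 5-[cis-4-(tert-butyldimethylsilyloxy)-1-(triethylsilyloxy)cyclohexyl]-1,4-bis[2-(trimethylsilyl)ethoxy]pyridin-2(1H)-one | c1c(OCC[Si](C)(C)C)c([C@]2(O[Si](CC)(CC)CC)CC[C@@H](O[Si](C)(C)C(C)(C)C)CC2)cn(OCC[Si](C)(C)C)c1=O | intermediate
16 | 5-[cis-4-(tert-butyldimethylsilyloxy)-1-(triethylsilyloxy)cyclohexyl]-3-iodo-1,4-bis[2-(trimethylsilyl)ethoxy]pyridin-2(1H)-one | Ic1c(OCC[Si](C)(C)C)c([C@]2(O[Si](CC)(CC)CC)CC[C@@H](O[Si](C)(C)C(C)(C)C)CC2)cn(OCC[Si](C)(C)C)c1=O | intermediate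
17 | (R)-4-benzyloxazolidin-2-one | O=C1N[C@H](Cc2ccccc2)CO1 | starting material
18 | butanoyl chloride | CCCC(=O)Cl | starting material
19 | (R)-4-benzyl-3-butanoyloxazolidin-2-one | CCCC(=O)N1[C@H](Cc2ccccc2)COC1=O | intermediate
20 | (R)-4-benzyl-3-[(2S)-2-(hydroxymethyl)butanoyl]oxazolidin-2-one | CC[C@H](C(=O)N1[C@H](Cc2ccccc2)COC1=O)CO | intermediate
21 | (R)-4-benzyl-3-[(2S)-2-{[(tert-butyldimethylsilyl)oxy]methyl}butanoyl]oxazolidin-2-one | CC[C@H](C(=O)N1[C@H](Cc2ccccc2)COC1=O)CO[Si](C)(C)C(C)(C)C | intermediate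
22 | (2R)-2-{[(tert-butyldimethylsilyl)oxy]methyl}butan-1-ol | CC[C@H](CO)CO[Si](C)(C)C(C)(C)C | intermediate
23 | (2S)-2-{[(tert-butyldimethylsilyl)oxy]methyl}butanal | CC[C@H](C=O)CO[Si](C)(C)C(C)(C)C | intermediate
24 | ethyl (2E,4E)-hexa-2,4-dienoate (ethyl sorbate) | CCOC(=O)/C=C/C=C/C | starting material
25 | ethyl (2E,4E)-6-bromohexa-2,4-dienoate | CCOC(=O)/C=C/C=C/CBr | intermediate
26 | ethyl (2E,4E)-6-(diethoxyphosphoryl)hexa-2,4-dienoate | CCOC(=O)/C=C/C=C/CP(=O)(OCC)OCC | intermediate
27 | ethyl (2E,4E,6E,8R)-8-{[(tert-butyldimethylsilyl)oxy]methyl}deca-2,4,6-trienoate | CC[C@H](/C=C/C=C/C=C/C(=O)OCC)CO[Si](C)(C)C(C)(C)C | intermediate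
28 | (2E,4E,6E,8R)-8-{[(tert-butyldimethylsilyl)oxy]methyl}deca-2,4,6-trien-1-ol | CC[C@H](/C=C/C=C/C=C/CO)CO[Si](C)(C)C(C)(C)C | intermediate
29 | (2E,4E,6E,8R)-8-{[(tert-butyldimethylsilyl)oxy]methyl}deca-2,4,6-trienal | CC[C@H](/C=C/C=C/C=C/C=O)CO[Si](C)(C)C(C)(C)C | intermediate
30 | C3 arylmagnesium chloride derived from 16 | Cl[Mg]c1c(OCC[Si](C)(C)C)c([C@]2(O[Si](CC)(CC)CC)CC[C@@H](O[Si](C)(C)C(C)(C)C)CC2)cn(OCC[Si](C)(C)C)c1=O | intermediate
31 | protected C1'' carbinol (both C1'' epimers; 8''R; ring B cis) | CC[C@H](/C=C/C=C/C=C/C(O)c1c(OCC[Si](C)(C)C)c([C@]2(O[Si](CC)(CC)CC)CC[C@@H](O[Si](C)(C)C(C)(C)C)CC2)cn(OCC[Si](C)(C)C)c1=O)CO[Si](C)(C)C(C)(C)C | intermediate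
32 | fully protected trienone | CC[C@H](/C=C/C=C/C=C/C(=O)c1c(OCC[Si](C)(C)C)c([C@]2(O[Si](CC)(CC)CC)CC[C@@H](O[Si](C)(C)C(C)(C)C)CC2)cn(OCC[Si](C)(C)C)c1=O)CO[Si](C)(C)C(C)(C)C | intermediate
33 | 1,4-dihydroxy-5-(cis-1,4-dihydroxycyclohexyl)-3-[(2E,4E,6E,8R)-8-(hydroxymethyl)deca-2,4,6-trienoyl]pyridin-2(1H)-one | CC[C@H](/C=C/C=C/C=C/C(=O)c1c(O)c([C@]2(O)CC[C@@H](O)CC2)cn(O)c1=O)CO | target

**Step count**
Total steps: 21. The longest linear sequence is 11 steps (steps 1–8 and 19–21). The side-chain branch (steps 9–13, 16–18 and 19–21) is equally long, and steps 14–15 make the phosphonate.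

**Steps most likely to fail**

1. **Step 5.**
   - Risk: intermolecular hydroboration may outrun ring formation and give oligomeric boranes. Boron may be placed at C2' or C6' and the silyloxy group then lost by beta-elimination. The borane may be tied up at the ring A carbonyl oxygen. The hindered borinane may take up CO too slowly.
   - Fallback: the polarity of the arms is reversed, setting out from 9. Exhaustive hydroboration with 9-BBN-H and oxidation with H2O2/NaOH gives the 1,5-diol F1. I2, PPh3 and imidazole convert it into the diiodide F2. Double alkylation of tosylmethyl isocyanide (NaH, DMSO/Et2O) closes ring B, the second alkylation again at C3'–C4', to give the isocyano sulfone F3. Brief hydrolysis with aq. HCl in THF at 0 °C comes back to the route at 13.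

2. **Step 3.**
   - Risk: the second vinyl nucleophile may add in conjugate fashion to the transient vinyl ketone, the nucleophile may attack C6 of ring A, or the push–pull ester may react too slowly.
   - Fallback: the two vinyl groups are introduced one at a time, setting out from 6. Me(MeO)NH·HCl and iPrMgCl give the Weinreb amide F4. Its chelated tetrahedral adduct with CH2=CHMgBr survives until a cold acidic quench and then releases the vinyl ketone 7, which is isolated this time. A separate 1,2-addition of CH2=CHCeCl2 at -78 °C comes back to the route at 8.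

3. **Step 6.**
   - Risk: facial selectivity may be poor if equatorial hydride attack competes or if the conformer with ring A axial is populated.
   - Fallback: the sterically amplified opposite selectivity is used and then inverted, setting out from 13. LiBH(s-Bu)3 in THF at -78 °C attacks from the equatorial side and gives the axial alcohol F5 (C4'-O trans to C1'-O). Mitsunobu inversion with 4-nitrobenzoic acid, PPh3 and DIAD gives the equatorial 4-nitrobenzoate F6. Methanolysis with K2CO3 in MeOH comes back to the route at 14.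

**Further compounds**
F1 | step 5 | 5-[1,5-dihydroxy-3-(triethylsilyloxy)pentan-3-yl]-1,4-bis[2-(trimethylsilyl)ethoxy]pyridin-2(1H)-one | OCCC(O[Si](CC)(CC)CC)(CCO)c1cn(OCC[Si](C)(C)C)c(=O)cc1OCC[Si](C)(C)C
F2 | step 5 | 5-[1,5-diiodo-3-(triethylsilyloxy)pentan-3-yl]-1,4-bis[2-(trimethylsilyl)ethoxy]pyridin-2(1H)-one | ICCC(O[Si](CC)(CC)CC)(CCI)c1cn(OCC[Si](C)(C)C)c(=O)cc1OCC[Si](C)(C)C
F3 | step 5 | 5-[4-isocyano-4-(4-methylbenzenesulfonyl)-1-(triethylsilyloxy)cyclohexyl]-1,4-bis[2-(trimethylsilyl)ethoxy]pyridin-2(1H)-one | [C-]#[N+]C1(S(=O)(=O)c2ccc(C)cc2)CCC(O[Si](CC)(CC)CC)(CC1)c1cn(OCC[Si](C)(C)C)c(=O)cc1OCC[Si](C)(C)C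
F4 | step 3 | N-methoxy-N-methyl-6-oxo-1,4-bis[2-(trimethylsilyl)ethoxy]-1,6-dihydropyridine-3-carboxamide | CON(C)C(=O)c1cn(OCC[Si](C)(C)C)c(=O)cc1OCC[Si](C)(C)C
F5 | step 6 | 5-[trans-4-hydroxy-1-(triethylsilyloxy)cyclohexyl]-1,4-bis[2-(trimethylsilyl)ethoxy]pyridin-2(1H)-one (C4'-O trans to C1'-O) | c1c(OCC[Si](C)(C)C)c([C@]2(O[Si](CC)(CC)CC)CC[C@H](O)CC2)cn(OCC[Si](C)(C)C)c1=O
F6 | step 6 | cis-4-[6-oxo-1,4-bis(2-trimethylsilylethoxy)-1,6-dihydropyridin-3-yl]-4-(triethylsilyloxy)cyclohexyl 4-nitrobenzoate (C4'-O cis to C1'-O) | c1c(OCC[Si](C)(C)C)c([C@]2(O[Si](CC)(CC)CC)CC[C@@H](OC(=O)c3ccc(cc3)[N+](=O)[O-])CC2)cn(OCC[Si](C)(C)C)c1=O
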